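**Retrosynthetic overview**
1. Target 22 is methyl (4S,5R,10S)-15-acetoxylabda-8,13E-dien-19-oate. Enabling feature: ring B (C5–C6–C7–C8–C9–C10) is a cyclohexene whose only double bond, C8=C9, lies opposite the C5–C6 bond, while C5 and C10 are also joined through C4–C3–C2–C1 of ring A. Ring B is therefore a Diels–Alder retron with ring A as the tether.
2. Key disconnection: C5–C10 and C6–C7 together, by intramolecular Diels–Alder reaction of the open-chain (E)-nitro triene 20 (dienophile C5=C6, diene C7=C8–C9=C10). Rings A and B form in the same step; the C6 nitro group is a traceless activator removed in the last step.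
3. 20 comes from α-formyl ester 17 (Henry reaction, elimination). The C4 quaternary centre comes from dimethyl (S)-malate 13 by two Fráter–Seebach alkylations (iodide 12, then MeI) and excision of the malate C1 carboxyl.
4. 12 comes from alkynol 7 by copper-catalysed anti-carbomagnesiation with Grignard reagent 8, C-methylation and dehydration, which sets the E tetrasubstituted C9=C10 alkene of the diene. Side chain 5 comes from 4-bromobut-1-yne 1 by carboalumination.

Key step: step 14

Remark: C1–C20 in the text are the labdane locants of the target and are used for the open-chain intermediates as well; quenches of the organometallic steps are written with water.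

**Step 1**
Reactants: 1 4-bromobut-1-yne
Product: 3 methyl (2E)-5-bromo-3-methylpent-2-enoate, via alkenylalane 2 (not isolated)
Conditions: Me3Al (2.5 equiv), Cp2ZrCl2 (0.25 equiv), CH2Cl2, 0 °C to rt; then ClCO2Me, 0 °C to rt; then H2O
Reagents that add atoms: trimethylaluminium C[Al](C)C; methyl chloroformate COC(=O)Cl
Why: Zirconium-catalysed carboalumination of a terminal alkyne (Negishi carboalumination) adds CH3 and Al syn with Al on the terminal carbon, which fixes the E trisubstituted C13=C14 alkene, and the alkenylalane should be C-acylated by the chloroformate with retention.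

**Step 2**
Reactants: 3 methyl (2E)-5-bromo-3-methylpent-2-enoate
Product: 4 (2E)-5-bromo-3-methylpent-2-en-1-ol
Conditions: i-Bu2AlH (2.2 equiv), CH2Cl2, −78 °C; then H2O
Reagents that add atoms: none
Why: 1,2-Reduction of an enoate by i-Bu2AlH should give the allylic alcohol without touching the primary bromide or the alkene geometry.

**Step 3**
Reactants: 4 (2E)-5-bromo-3-methylpent-2-en-1-ol
Product: 5 {[(2E)-5-bromo-3-methylpent-2-en-1-yl]oxy}(tert-butyl)dimethylsilane
Conditions: t-BuMe2SiCl, imidazole, CH2Cl2, 0 °C to rt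
Reagents that add atoms: tert-butyldimethylsilyl chloride CC(C)(C)[Si](C)(C)Cl
Why: Standard silylation of a primary alcohol gives an ether that survives the Grignard, amide-base and hydroxide steps and is removed by fluoride in step 12.

**Step 4**
Reactants: 6 5-chloropent-1-yne
Product: 7 7-chloro-2-methylhept-3-yn-2-ol
Conditions: n-BuLi (1.05 equiv), THF, −78 °C; acetone, −78 to 0 °C; then H2O
Reagents that add atoms: acetone CC(C)=O
Why: Addition of the lithium acetylide to acetone installs C8 with C7 and C17 as a tertiary propargylic alcohol, while the primary chloride is inert at this temperature.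

**Step 5**
Reactants: 5 {[(2E)-5-bromo-3-methylpent-2-en-1-yl]oxy}(tert-butyl)dimethylsilane; 7 7-chloro-2-methylhept-3-yn-2-ol
Product: 10 (3E)-3-[(3E)-5-{[tert-butyl(dimethyl)silyl]oxy}-3-methylpent-3-en-1-yl]-7-chloro-2,4-dimethylhept-3-en-2-ol, via Grignard reagent 8 (not isolated), via oxamagnesacycle 9 (not isolated)
Conditions: 5, Mg, THF, 25 °C; 7, i-PrMgCl (1.0 equiv), THF, 0 °C; then 8 (2 equiv), CuI (0.2 equiv), THF–toluene, −20 °C to rt; then MeI (excess), DMPU, 0 °C to rt; then H2O
Reagents that add atoms: iodomethane CI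
Why: Copper-catalysed carbomagnesiation of a propargylic alkoxide is an anti addition that puts the alkyl group on the carbinol-bearing alkyne carbon (C9) and magnesium on C10, held cis to the carbinol in the five-membered magnesacycle 9, so C-methylation with retention should place C20 cis to C8 and the chloropropyl chain cis to C11, that is the E tetrasubstituted alkene.

**Step 6**
Reactants: 10 (3E)-3-[(3E)-5-{[tert-butyl(dimethyl)silyl]oxy}-3-methylpent-3-en-1-yl]-7-chloro-2,4-dimethylhept-3-en-2-ol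
Product: 11 tert-butyl{[(2E,6E)-10-chloro-3,7-dimethyl-6-(prop-1-en-2-yl)deca-2,6-dien-1-yl]oxy}dimethylsilane
Conditions: methyl N-(triethylammoniosulfonyl)carbamate (Burgess reagent, 1.5 equiv), toluene, 50 °C
Reagents that add atoms: none
Why: Burgess dehydration is a syn elimination through the sulfamate ester, and since C9 bears no hydrogen only a methyl hydrogen can be lost, which should give the isopropenyl group (C7=C8) and thus the 1,3-diene with the C9=C10 geometry unchanged.

**Step 7**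
Reactants: 11 tert-butyl{[(2E,6E)-10-chloro-3,7-dimethyl-6-(prop-1-en-2-yl)deca-2,6-dien-1-yl]oxy}dimethylsilane
Product: 12 tert-butyl{[(2E,6E)-10-iodo-3,7-dimethyl-6-(prop-1-en-2-yl)deca-2,6-dien-1-yl]oxy}dimethylsilane
Conditions: NaI (5 equiv), acetone, reflux
Reagents that add atoms: sodium iodide [Na+].[I-]
Why: Finkelstein exchange turns the unreactive primary chloride into the iodide needed for enolate alkylation.

**Step 8**
Reactants: 12 tert-butyl{[(2E,6E)-10-iodo-3,7-dimethyl-6-(prop-1-en-2-yl)deca-2,6-dien-1-yl]oxy}dimethylsilane; 13 dimethyl (2S)-2-hydroxybutanedioate (dimethyl (S)-malate)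
Product: 14 dimethyl (2S,3R)-3-[(4E,8E)-10-{[tert-butyl(dimethyl)silyl]oxy}-4,8-dimethyl-5-(prop-1-en-2-yl)deca-4,8-dien-1-yl]-2-hydroxybutanedioate
Conditions: 13 (2.5 equiv), LiN(SiMe3)2 (5.0 equiv), THF, −78 to −20 °C; then 12, DMPU, −78 to 0 °C; then H2O
Reagents that add atoms: none
Why: Fráter–Seebach alkylation: the lithium-chelated alkoxide enolate of the malate should be alkylated by the primary iodide anti to the C2 ester group, and the new centre need not be pure because it is planarised again in step 9.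

**Step 9**
Reactants: 14 dimethyl (2S,3R)-3-[(4E,8E)-10-{[tert-butyl(dimethyl)silyl]oxy}-4,8-dimethyl-5-(prop-1-en-2-yl)deca-4,8-dien-1-yl]-2-hydroxybutanedioate
Product: 15 dimethyl (2S,3S)-3-[(4E,8E)-10-{[tert-butyl(dimethyl)silyl]oxy}-4,8-dimethyl-5-(prop-1-en-2-yl)deca-4,8-dien-1-yl]-2-hydroxy-3-methylbutanedioate
Conditions: LiN(i-Pr)2 (2.3 equiv), THF, −78 to −30 °C; MeI, −78 to −10 °C; then H2O
Reagents that add atoms: iodomethane CI
Why: Second Fráter–Seebach alkylation: the chelated tetrasubstituted enolate is methylated again anti to the C2 ester group, so the order of introduction (chain first, methyl second) should set the quaternary carbon as 3S (C4 of the target), the minor epimer being removable by chromatography.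

**Step 10**
Reactants: 15 dimethyl (2S,3S)-3-[(4E,8E)-10-{[tert-butyl(dimethyl)silyl]oxy}-4,8-dimethyl-5-(prop-1-en-2-yl)deca-4,8-dien-1-yl]-2-hydroxy-3-methylbutanedioate
Product: 16 (2S,3S)-3-[(4E,8E)-10-{[tert-butyl(dimethyl)silyl]oxy}-4,8-dimethyl-5-(prop-1-en-2-yl)deca-4,8-dien-1-yl]-2-hydroxy-4-methoxy-3-methyl-4-oxobutanoic acid
Conditions: LiOH·H2O (1.2 equiv), THF/H2O, 0 °C; then 1 M HCl to pH 3
Reagents that add atoms: lithium hydroxide [Li+].[OH-]
Why: Saponification is expected at the unhindered α-hydroxy ester only, because the other ester sits on a quaternary, neopentyl-type carbon.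

**Step 11**
Reactants: 16 (2S,3S)-3-[(4E,8E)-10-{[tert-butyl(dimethyl)silyl]oxy}-4,8-dimethyl-5-(prop-1-en-2-yl)deca-4,8-dien-1-yl]-2-hydroxy-4-methoxy-3-methyl-4-oxobutanoic acid
Product: 17 methyl (2S,6E,10E)-12-{[tert-butyl(dimethyl)silyl]oxy}-2-formyl-2,6,10-trimethyl-7-(prop-1-en-2-yl)dodeca-6,10-dienoate
Conditions: Pb(OAc)4 (1.1 equiv), CH2Cl2, −20 to 0 °C
Reagents that add atoms: none
Why: Oxidative decarboxylation of an α-hydroxy acid by Pb(OAc)4 (a glycol-type cleavage) should give the non-enolisable C5 aldehyde faster than tetravalent lead attacks the alkenes, and the quaternary centre is untouched.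

**Step 12**
Reactants: 17 methyl (2S,6E,10E)-12-{[tert-butyl(dimethyl)silyl]oxy}-2-formyl-2,6,10-trimethyl-7-(prop-1-en-2-yl)dodeca-6,10-dienoate
Product: 18 methyl (2S,6E,10E)-12-hydroxy-2-(1-hydroxy-2-nitroethyl)-2,6,10-trimethyl-7-(prop-1-en-2-yl)dodeca-6,10-dienoate (both carbinol epimers)
Conditions: MeNO2 (10 equiv), Bu4NF·3H2O (1.5 equiv), THF, 0 °C to rt
Reagents that add atoms: nitromethane C[N+](=O)[O-]
Why: Fluoride-mediated Henry reaction: Bu4NF generates the nitronate, which adds to the non-enolisable aldehyde to bring in C6, and the same reagent cleaves the primary silyl ether, so the diol should form in one operation (the C5 carbinol configuration is of no consequence).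

**Step 13**
Reactants: 18 methyl (2S,6E,10E)-12-hydroxy-2-(1-hydroxy-2-nitroethyl)-2,6,10-trimethyl-7-(prop-1-en-2-yl)dodeca-6,10-dienoate
Product: 20 methyl (2S,6E,10E)-12-acetoxy-2,6,10-trimethyl-2-[(E)-2-nitroethenyl]-7-(prop-1-en-2-yl)dodeca-6,10-dienoate, via nitro diacetate 19 (not isolated)
Conditions: Ac2O (3 equiv), Et3N (5 equiv), DMAP (0.1 equiv), CH2Cl2, 0 °C to rt
Reagents that add atoms: acetic anhydride CC(=O)OC(C)=O
Why: Acetylation of both hydroxyl groups is followed by E1cB loss of acetic acid from the β-acetoxy nitro unit, which should give the conjugated E nitroalkene (no γ-hydrogen, so no deconjugation) and leave the primary allylic acetate of the target in place.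

**Step 14**
Reactants: 20 methyl (2S,6E,10E)-12-acetoxy-2,6,10-trimethyl-2-[(E)-2-nitroethenyl]-7-(prop-1-en-2-yl)dodeca-6,10-dienoate
Product: 21 methyl (4S,5R,6S,10S)-15-acetoxy-6-nitrolabda-8,13E-dien-19-oate (trans-fused; 6-nitro cis to H-5)
Conditions: toluene (0.01 M), 2,6-di-tert-butyl-4-methylphenol (0.1 equiv), 100 °C, sealed tube
Reagents that add atoms: none
Why: The (E)-nitroalkene (C5=C6) and the tetrasubstituted diene (C7=C8–C9=C10), joined by the chain C4–C3–C2–C1, should undergo a concerted, asynchronous normal-demand [4+2] cycloaddition, the closest known reaction type being the thermal intramolecular Diels–Alder reaction of (E)-1-nitrodeca-1,7,9-trienes to trans-fused nitrodecalins. Ring B is closed as the cycloadduct ring itself (suprafacial on both components, new bonds C6–C7 and C5–C10, new C8=C9 double bond), and ring A is closed by the same C5–C10 bond in the fused mode through a chair-like arrangement of the tether. C6 and C5 follow from the E geometry of the dienophile (nitro cis to H-5), and C10 relative to C5 follows from the diene geometry (C20 methyl inside, tether outside) together with the tether-exo, nitro-endo transition state, which gives the trans ring fusion with the angular methyl anti to H-5. The absolute sense at C5 and C10 is relayed from C4: of the two chair-like trans transition states, the one with CO2Me axial and CH3 equatorial on the forming ring A avoids a methyl/methyl 1,3-diaxial contact with the incipient angular methyl and leads to the 4S,5R,10S array. The step needs π-facial selectivity, trans over cis fusion and a diene reactive enough despite its inside methyl; these are to be secured by the C4 substituents, the endo preference of the nitro group and the LUMO lowering by the nitro group, which should let the cycloaddition run below the temperature of 1,5-hydrogen shifts in the diene.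

**Step 15**
Reactants: 21 methyl (4S,5R,6S,10S)-15-acetoxy-6-nitrolabda-8,13E-dien-19-oate
Product: 22 methyl (4S,5R,10S)-15-acetoxylabda-8,13E-dien-19-oate (target)
Conditions: Bu3SnH (5 equiv), AIBN (0.3 equiv, in portions), toluene, 110 °C
Reagents that add atoms: none
Why: Radical denitration: the stannyl radical adds to a nitro oxygen, the adduct loses Bu3SnONO to give the secondary C6 radical, which abstracts hydrogen from Bu3SnH, so the activating group is replaced by hydrogen at a carbon that is not stereogenic in the product while ester, acetate and alkenes should be inert.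

**Compound list**
1 | 4-bromobut-1-yne | C#CCCBr | starting material
2 | [(1E)-4-bromo-2-methylbut-1-en-1-yl]dimethylalane | C[Al](C)/C=C(C)/CCBr | intermediate
3 | methyl (2E)-5-bromo-3-methylpent-2-enoate | COC(=O)/C=C(C)/CCBr | intermediate
4 | (2E)-5-bromo-3-methylpent-2-en-1-ol | OC/C=C(C)/CCBr | intermediate
5 | {[(2E)-5-bromo-3-methylpent-2-en-1-yl]oxy}(tert-butyl)dimethylsilane | CC(C)(C)[Si](C)(C)OC/C=C(C)/CCBr | intermediate
6 | 5-chloropent-1-yne | C#CCCCCl | starting material
7 | 7-chloro-2-methylhept-3-yn-2-ol | CC(C)(O)C#CCCCCl | intermediate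
8 | [(3E)-5-{[tert-butyl(dimethyl)silyl]oxy}-3-methylpent-3-en-1-yl]magnesium bromide | CC(C)(C)[Si](C)(C)OC/C=C(C)/CC[Mg]Br | intermediate
9 | cyclic alkenylmagnesium alkoxide (2,5-dihydro-1,2-oxamagnesole; Mg bonded to the C8 oxygen and to C10, C9 carrying the side chain, C10 the 3-chloropropyl group) | ClCCCC1=C(CC/C(C)=C/CO[Si](C)(C)C(C)(C)C)C(C)(C)O[Mg]1 | intermediate
10 | (3E)-3-[(3E)-5-{[tert-butyl(dimethyl)silyl]oxy}-3-methylpent-3-en-1-yl]-7-chloro-2,4-dimethylhept-3-en-2-ol | ClCCC/C(C)=C(\CC/C(C)=C/CO[Si](C)(C)C(C)(C)C)C(C)(C)O | intermediate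
11 | tert-butyl{[(2E,6E)-10-chloro-3,7-dimethyl-6-(prop-1-en-2-yl)deca-2,6-dien-1-yl]oxy}dimethylsilane | ClCCC/C(C)=C(\CC/C(C)=C/CO[Si](C)(C)C(C)(C)C)C(C)=C | intermediate
12 | tert-butyl{[(2E,6E)-10-iodo-3,7-dimethyl-6-(prop-1-en-2-yl)deca-2,6-dien-1-yl]oxy}dimethylsilane | ICCC/C(C)=C(\CC/C(C)=C/CO[Si](C)(C)C(C)(C)C)C(C)=C | intermediate
13 | dimethyl (2S)-2-hydroxybutanedioate (dimethyl (S)-malate) | COC(=O)C[C@H](O)C(=O)OC | starting material
14 | dimethyl (2S,3R)-3-[(4E,8E)-10-{[tert-butyl(dimethyl)silyl]oxy}-4,8-dimethyl-5-(prop-1-en-2-yl)deca-4,8-dien-1-yl]-2-hydroxybutanedioate | COC(=O)[C@H](CCC/C(C)=C(\CC/C(C)=C/CO[Si](C)(C)C(C)(C)C)C(C)=C)[C@H](O)C(=O)OC | intermediate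
15 | dimethyl (2S,3S)-3-[(4E,8E)-10-{[tert-butyl(dimethyl)silyl]oxy}-4,8-dimethyl-5-(prop-1-en-2-yl)deca-4,8-dien-1-yl]-2-hydroxy-3-methylbutanedioate | COC(=O)[C@@](C)(CCC/C(C)=C(\CC/C(C)=C/CO[Si](C)(C)C(C)(C)C)C(C)=C)[C@H](O)C(=O)OC | intermediate
16 | (2S,3S)-3-[(4E,8E)-10-{[tert-butyl(dimethyl)silyl]oxy}-4,8-dimethyl-5-(prop-1-en-2-yl)deca-4,8-dien-1-yl]-2-hydroxy-4-methoxy-3-methyl-4-oxobutanoic acid | COC(=O)[C@@](C)(CCC/C(C)=C(\CC/C(C)=C/CO[Si](C)(C)C(C)(C)C)C(C)=C)[C@H](O)C(=O)O | intermediate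
17 | methyl (2S,6E,10E)-12-{[tert-butyl(dimethyl)silyl]oxy}-2-formyl-2,6,10-trimethyl-7-(prop-1-en-2-yl)dodeca-6,10-dienoate | COC(=O)[C@@](C)(CCC/C(C)=C(\CC/C(C)=C/CO[Si](C)(C)C(C)(C)C)C(C)=C)C=O | intermediate
18 | methyl (2S,6E,10E)-12-hydroxy-2-(1-hydroxy-2-nitroethyl)-2,6,10-trimethyl-7-(prop-1-en-2-yl)dodeca-6,10-dienoate (carbinol epimers) | COC(=O)[C@@](C)(CCC/C(C)=C(\CC/C(C)=C/CO)C(C)=C)C(O)C[N+](=O)[O-] | intermediate
19 | methyl (2S,6E,10E)-12-acetoxy-2-(1-acetoxy-2-nitroethyl)-2,6,10-trimethyl-7-(prop-1-en-2-yl)dodeca-6,10-dienoate | COC(=O)[C@@](C)(CCC/C(C)=C(\CC/C(C)=C/COC(C)=O)C(C)=C)C(OC(C)=O)C[N+](=O)[O-] | intermediate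
20 | methyl (2S,6E,10E)-12-acetoxy-2,6,10-trimethyl-2-[(E)-2-nitroethenyl]-7-(prop-1-en-2-yl)dodeca-6,10-dienoate | COC(=O)[C@@](C)(CCC/C(C)=C(\CC/C(C)=C/COC(C)=O)C(C)=C)/C=C/[N+](=O)[O-] | intermediate
21 | methyl (4S,5R,6S,10S)-15-acetoxy-6-nitrolabda-8,13E-dien-19-oate | COC(=O)[C@@]1(C)CCC[C@]2(C)C(CC/C(C)=C/COC(C)=O)=C(C)C[C@H]([N+](=O)[O-])[C@@H]12 | intermediate
22 | methyl (4S,5R,10S)-15-acetoxylabda-8,13E-dien-19-oate | COC(=O)[C@@]1(C)CCC[C@]2(C)C(CC/C(C)=C/COC(C)=O)=C(C)CC[C@@H]12 | target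

**Step count**
Total: 15 steps. Longest linear sequence: 14 steps (steps 1–3 and 5–15, from 4-bromobut-1-yne). Alkynol 7 takes one step (step 4, from 5-chloropent-1-yne) and joins in step 5.

**Steps most likely to fail**

Step 5. The carbomagnesiation may stall or lose regio- and anti-selectivity at the hindered internal tertiary alkoxide. The homoallylic Grignard reagent may also decay by ring closure and β-elimination, or the magnesacycle may be protonated instead of methylated. The fallback sets out from bromide 5 and comes back at iodide 12, building the tetrasubstituted alkene by stereoretentive cross-coupling of an enol tosylate. Because a 3-chloropropylborane would close to cyclopropane under the basic coupling conditions, the three-carbon unit is carried as a triethylsilyl ether. Alkylation of methyl acetoacetate with 5 (K2CO3, NaI, acetone) should give racemic methyl (5E)-2-acetyl-7-{[tert-butyl(dimethyl)silyl]oxy}-5-methylhept-5-enoate F1. Enol tosylation under non-chelating conditions (4-methylbenzenesulfonyl chloride, N-methylimidazole, Et3N, MeCN) should give the E enol tosylate methyl (2E,5E)-7-{[tert-butyl(dimethyl)silyl]oxy}-5-methyl-2-{1-[(4-methylbenzenesulfonyl)oxy]ethylidene}hept-5-enoate F2, with the sulfonyloxy group cis to C11. Hydroboration of triethyl(prop-2-en-1-yloxy)silane with 9-borabicyclo[3.3.1]nonane gives 9-{3-[(triethylsilyl)oxy]propyl}-9-borabicyclo[3.3.1]nonane F3. Its Suzuki–Miyaura coupling with F2 (Pd(OAc)2, 2-dicyclohexylphosphino-2',6'-dimethoxybiphenyl, K3PO4, THF/H2O) should proceed with retention to the tetrasubstituted enoate methyl (2E,5E)-7-{[tert-butyl(dimethyl)silyl]oxy}-5-methyl-2-{5-[(triethylsilyl)oxy]pentan-2-ylidene}hept-5-enoate F4. Double addition of MeLi/CeCl3 (THF, −78 °C) should give the tertiary alcohol (3E)-3-[(3E)-5-{[tert-butyl(dimethyl)silyl]oxy}-3-methylpent-3-en-1-yl]-2,4-dimethyl-7-[(triethylsilyl)oxy]hept-3-en-2-ol F5. Burgess dehydration as in step 6 should give the diene (2E,6E)-1-{[tert-butyl(dimethyl)silyl]oxy}-3,7-dimethyl-6-(prop-1-en-2-yl)-10-[(triethylsilyl)oxy]deca-2,6-diene F6. Selective cleavage of the more labile triethylsilyl ether (pyridinium 4-methylbenzenesulfonate, MeOH/CH2Cl2, 0 °C) should give (4E,8E)-10-{[tert-butyl(dimethyl)silyl]oxy}-4,8-dimethyl-5-(prop-1-en-2-yl)deca-4,8-dien-1-ol F7. Appel iodination (I2, PPh3, imidazole, CH2Cl2, 0 °C) gives 12.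

Step 14. The cycloaddition may show poor π-facial discrimination by the C4 centre, competing cis-fused closure, or thermal decay of the nitroalkene before the hindered diene reacts. The fallback sets out from aldehyde 17 and comes back at 22, replacing thermal substrate control by low-temperature iminium catalysis with reagent control. Wittig reaction of 17 with (triphenylphosphoranylidene)acetaldehyde should give the E enal methyl (2S,6E,10E)-12-{[tert-butyl(dimethyl)silyl]oxy}-2,6,10-trimethyl-2-[(E)-3-oxoprop-1-en-1-yl]-7-(prop-1-en-2-yl)dodeca-6,10-dienoate F8. Desilylation with HF·pyridine gives the enal alcohol methyl (2S,6E,10E)-12-hydroxy-2,6,10-trimethyl-2-[(E)-3-oxoprop-1-en-1-yl]-7-(prop-1-en-2-yl)dodeca-6,10-dienoate F9, and Ac2O/pyridine gives the enal acetate methyl (2S,6E,10E)-12-acetoxy-2,6,10-trimethyl-2-[(E)-3-oxoprop-1-en-1-yl]-7-(prop-1-en-2-yl)dodeca-6,10-dienoate F10. Intramolecular Diels–Alder reaction of F10 under catalysis by the matched enantiomer of 5-benzyl-2-tert-butyl-3-methylimidazolidin-4-one trifluoroacetate (MeCN/H2O, 0 °C) should give methyl (4S,5R,6S,10S)-15-acetoxy-6-formyllabda-8,13E-dien-19-oate F11. Decarbonylation of F11 with RhCl(PPh3)3 (1.1 equiv, toluene, reflux) gives 22.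

Step 15. C–N homolysis of an unactivated secondary nitro group may be slow, giving incomplete conversion, partial reduction at nitrogen, or alkene isomerisation by reversible stannyl radical addition. The fallback sets out from aldehyde 17 and comes back at 22, using a sulfone as the traceless activator. Horner–Wadsworth–Emmons reaction of 17 with diethyl [(phenylsulfonyl)methyl]phosphonate (NaH, THF) should give the E vinyl sulfone methyl (2S,6E,10E)-12-{[tert-butyl(dimethyl)silyl]oxy}-2,6,10-trimethyl-2-[(E)-2-(phenylsulfonyl)ethenyl]-7-(prop-1-en-2-yl)dodeca-6,10-dienoate F12. Thermal intramolecular Diels–Alder reaction (toluene, 150–170 °C) should give methyl (4S,5R,6S,10S)-15-{[tert-butyl(dimethyl)silyl]oxy}-6-(phenylsulfonyl)labda-8,13E-dien-19-oate F13. Reductive desulfonylation with sodium amalgam (Na/Hg, Na2HPO4, MeOH/THF, −20 °C) gives methyl (4S,5R,10S)-15-{[tert-butyl(dimethyl)silyl]oxy}labda-8,13E-dien-19-oate F14. Bu4NF gives methyl (4S,5R,10S)-15-hydroxylabda-8,13E-dien-19-oate F15, and Ac2O/pyridine gives 22.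

**Further compounds**
F1 | step 5 | methyl (5E)-2-acetyl-7-{[tert-butyl(dimethyl)silyl]oxy}-5-methylhept-5-enoate | COC(=O)C(CC/C(C)=C/CO[Si](C)(C)C(C)(C)C)C(C)=O
F2 | step 5 | methyl (2E,5E)-7-{[tert-butyl(dimethyl)silyl]oxy}-5-methyl-2-{1-[(4-methylbenzenesulfonyl)oxy]ethylidene}hept-5-enoate | Cc1ccc(cc1)S(=O)(=O)O/C(C)=C(\CC/C(C)=C/CO[Si](C)(C)C(C)(C)C)C(=O)OC
F3 | step 5 | 9-{3-[(triethylsilyl)oxy]propyl}-9-borabicyclo[3.3.1]nonane | CC[Si](CC)(CC)OCCCB1C2CCCC1CCC2
F4 | step 5 | methyl (2E,5E)-7-{[tert-butyl(dimethyl)silyl]oxy}-5-methyl-2-{5-[(triethylsilyl)oxy]pentan-2-ylidene}hept-5-enoate | CC[Si](CC)(CC)OCCC/C(C)=C(\CC/C(C)=C/CO[Si](C)(C)C(C)(C)C)C(=O)OC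
F5 | step 5 | (3E)-3-[(3E)-5-{[tert-butyl(dimethyl)silyl]oxy}-3-methylpent-3-en-1-yl]-2,4-dimethyl-7-[(triethylsilyl)oxy]hept-3-en-2-ol | CC[Si](CC)(CC)OCCC/C(C)=C(\CC/C(C)=C/CO[Si](C)(C)C(C)(C)C)C(C)(C)O
F6 | step 5 | (2E,6E)-1-{[tert-butyl(dimethyl)silyl]oxy}-3,7-dimethyl-6-(prop-1-en-2-yl)-10-[(triethylsilyl)oxy]deca-2,6-diene | CC[Si](CC)(CC)OCCC/C(C)=C(\CC/C(C)=C/CO[Si](C)(C)C(C)(C)C)C(C)=C
F7 | step 5 | (4E,8E)-10-{[tert-butyl(dimethyl)silyl]oxy}-4,8-dimethyl-5-(prop-1-en-2-yl)deca-4,8-dien-1-ol | OCCC/C(C)=C(\CC/C(C)=C/CO[Si](C)(C)C(C)(C)C)C(C)=C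
F8 | step 14 | methyl (2S,6E,10E)-12-{[tert-butyl(dimethyl)silyl]oxy}-2,6,10-trimethyl-2-[(E)-3-oxoprop-1-en-1-yl]-7-(prop-1-en-2-yl)dodeca-6,10-dienoate | COC(=O)[C@@](C)(CCC/C(C)=C(\CC/C(C)=C/CO[Si](C)(C)C(C)(C)C)C(C)=C)/C=C/C=O
F9 | step 14 | methyl (2S,6E,10E)-12-hydroxy-2,6,10-trimethyl-2-[(E)-3-oxoprop-1-en-1-yl]-7-(prop-1-en-2-yl)dodeca-6,10-dienoate | COC(=O)[C@@](C)(CCC/C(C)=C(\CC/C(C)=C/CO)C(C)=C)/C=C/C=O
F10 | step 14 | methyl (2S,6E,10E)-12-acetoxy-2,6,10-trimethyl-2-[(E)-3-oxoprop-1-en-1-yl]-7-(prop-1-en-2-yl)dodeca-6,10-dienoate | COC(=O)[C@@](C)(CCC/C(C)=C(\CC/C(C)=C/COC(C)=O)C(C)=C)/C=C/C=O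
F11 | step 14 | methyl (4S,5R,6S,10S)-15-acetoxy-6-formyllabda-8,13E-dien-19-oate | COC(=O)[C@@]1(C)CCC[C@]2(C)C(CC/C(C)=C/COC(C)=O)=C(C)C[C@H](C=O)[C@@H]12
F12 | step 15 | methyl (2S,6E,10E)-12-{[tert-butyl(dimethyl)silyl]oxy}-2,6,10-trimethyl-2-[(E)-2-(phenylsulfonyl)ethenyl]-7-(prop-1-en-2-yl)dodeca-6,10-dienoate | COC(=O)[C@@](C)(CCC/C(C)=C(\CC/C(C)=C/CO[Si](C)(C)C(C)(C)C)C(C)=C)/C=C/S(=O)(=O)c1ccccc1
F13 | step 15 | methyl (4S,5R,6S,10S)-15-{[tert-butyl(dimethyl)silyl]oxy}-6-(phenylsulfonyl)labda-8,13E-dien-19-oate | COC(=O)[C@@]1(C)CCC[C@]2(C)C(CC/C(C)=C/CO[Si](C)(C)C(C)(C)C)=C(C)C[C@H](S(=O)(=O)c3ccccc3)[C@@H]12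
F14 | step 15 | methyl (4S,5R,10S)-15-{[tert-butyl(dimethyl)silyl]oxy}labda-8,13E-dien-19-oate | COC(=O)[C@@]1(C)CCC[C@]2(C)C(CC/C(C)=C/CO[Si](C)(C)C(C)(C)C)=C(C)CC[C@@H]12
F15 | step 15 | methyl (4S,5R,10S)-15-hydroxylabda-8,13E-dien-19-oate | COC(=O)[C@@]1(C)CCC[C@]2(C)C(CC/C(C)=C/CO)=C(C)CC[C@@H]12
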